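**Assumption (numbering convention):** atoms carry germacranolide numbers (C1–C10 carbocycle, C11–C13 lactone carbons, C14 and C15 methyls); "8β" is the C8 configuration of the target and "8α" its epimer.

## Retrosynthetic overview

1. Target ⇐ C8 ester installed last but one, by Mitsunobu inversion of the 8α-alcohol 38 with acid 25; the C9 PMB ether comes off last.
2. Bridged 3(2H)-furanone ⇐ transannular oxa-cyclisation of a ten-membered α'-hydroxy ynone ⇐ intramolecular alkynylchromium/aldehyde closure of C1–C2.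
3. Open-chain precursor ⇐ intermolecular zinc-mediated carbonyl allylation (C7–C8) of aldehyde 10 with bromobutenolide 19; this step also unveils the α-methylene-γ-lactone and sets C7 and C8.
4. Aldehyde 10 ⇐ diethyl L-tartrate (C9 from the pool, C10 by chelation-controlled MeMgBr addition). Butenolide 19 ⇐ acrolein and propynyl Grignard (Red-Al/I2, lipase resolution, ring-closing metathesis).
5. Ring order: butenolide → α-methylene-γ-lactone (in the coupling) → ten-membered carbocycle → furanone.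

The stereochemical outcome of the coupling (8α) and the feasibility of the macrocyclisation and late inversion are predictions from transition-state models and analogy; none of this has been run.

## Route

### Eastern aldehyde (C8–C10, C1, C14)

Step 1
Reactants: 1 diethyl L-tartrate
Product: 2 diethyl (4R,5R)-2-(4-methoxyphenyl)-1,3-dioxolane-4,5-dicarboxylate
Conditions: 4-MeOC6H4CH(OMe)2, CSA (cat.), toluene, reflux (MeOH distilled off)
Reagents that add atoms: p-anisaldehyde dimethyl acetal, COC(OC)c1ccc(OC)cc1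
Why: Acid-catalysed transacetalisation of the 1,2-diol; both stereocentres are untouched and the C2 symmetry makes the acetal carbon non-stereogenic.

Step 2
Reactants: 2 diethyl (4R,5R)-2-(4-methoxyphenyl)-1,3-dioxolane-4,5-dicarboxylate
Product: 3 [(4S,5S)-2-(4-methoxyphenyl)-1,3-dioxolane-4,5-diyl]dimethanol
Conditions: LiAlH4, THF, 0 °C to rt
Reagents that add atoms: none
Why: Hydride reduction of both esters to primary alcohols; the acetal is inert to LiAlH4.

Step 3
Reactants: 3 [(4S,5S)-2-(4-methoxyphenyl)-1,3-dioxolane-4,5-diyl]dimethanol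
Product: 4 (4S,5S)-4,5-bis{[(tert-butyldimethylsilyl)oxy]methyl}-2-(4-methoxyphenyl)-1,3-dioxolane
Conditions: TBSCl, imidazole, DMF, rt
Reagents that add atoms: tert-butyldimethylsilyl chloride, CC(C)(C)[Si](C)(C)Cl
Why: Standard silylation of the two equivalent primary alcohols.

Step 4
Reactants: 4 (4S,5S)-4,5-bis{[(tert-butyldimethylsilyl)oxy]methyl}-2-(4-methoxyphenyl)-1,3-dioxolane
Product: 5 (2S,3S)-1,4-bis[(tert-butyldimethylsilyl)oxy]-3-[(4-methoxybenzyl)oxy]butan-2-ol
Conditions: iBu2AlH (DIBAL-H), CH2Cl2, −78 to 0 °C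
Reagents that add atoms: none
Why: Reductive opening of the p-methoxybenzylidene acetal; because the acetal is C2-symmetric either C–O cleavage gives the same mono-PMB ether.

Step 5
Reactants: 5 (2S,3S)-1,4-bis[(tert-butyldimethylsilyl)oxy]-3-[(4-methoxybenzyl)oxy]butan-2-ol
Product: 6 (3S)-1,4-bis[(tert-butyldimethylsilyl)oxy]-3-[(4-methoxybenzyl)oxy]butan-2-one
Conditions: Dess–Martin periodinane, NaHCO3, CH2Cl2, rt
Reagents that add atoms: none
Why: Dess–Martin oxidation under buffered, non-basic conditions, so the α-alkoxy stereocentre (future C9) is not epimerised.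

Step 6
Reactants: 6 (3S)-1,4-bis[(tert-butyldimethylsilyl)oxy]-3-[(4-methoxybenzyl)oxy]butan-2-one
Product: 7 (2R,3S)-1,4-bis[(tert-butyldimethylsilyl)oxy]-3-[(4-methoxybenzyl)oxy]-2-methylbutan-2-ol
Conditions: MeMgBr, Et2O/CH2Cl2, −78 °C
Reagents that add atoms: methylmagnesium bromide, C[Mg]Br
Why: Cram-chelate Grignard addition: magnesium bridges the carbonyl and the α-OPMB oxygen (the silyl ethers do not chelate) and methyl enters from the face of the α-hydrogen, which sets the quaternary carbinol (future C10) as 2R.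

Step 7
Reactants: 7 (2R,3S)-1,4-bis[(tert-butyldimethylsilyl)oxy]-3-[(4-methoxybenzyl)oxy]-2-methylbutan-2-ol
Product: 8 (2R,3S)-3-[(4-methoxybenzyl)oxy]-2-methylbutane-1,2,4-triol
Conditions: Bu4NF, THF, rt
Reagents that add atoms: none
Why: Fluoride-mediated cleavage of both primary silyl ethers; the PMB ether and the stereocentres are unaffected.

Step 8
Reactants: 8 (2R,3S)-3-[(4-methoxybenzyl)oxy]-2-methylbutane-1,2,4-triol
Product: 9 (2S)-2-[(4-methoxybenzyl)oxy]-2-[(4R)-2,2,4-trimethyl-1,3-dioxolan-4-yl]ethan-1-ol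
Conditions: Me2C(OMe)2, CSA (cat.), acetone, rt
Reagents that add atoms: 2,2-dimethoxypropane, COC(C)(C)OC
Why: Thermodynamic acetonide formation selects the five-membered dioxolane on the primary/tertiary 1,2-diol over six- or seven-membered alternatives, leaving only the C8 primary alcohol free.

Step 9
Reactants: 9 (2S)-2-[(4-methoxybenzyl)oxy]-2-[(4R)-2,2,4-trimethyl-1,3-dioxolan-4-yl]ethan-1-ol
Product: 10 (2R)-2-[(4-methoxybenzyl)oxy]-2-[(4R)-2,2,4-trimethyl-1,3-dioxolan-4-yl]acetaldehyde
Conditions: Dess–Martin periodinane, NaHCO3, CH2Cl2, 0 °C to rt; used crude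
Reagents that add atoms: none
Why: Buffered Dess–Martin oxidation gives the α-alkoxy aldehyde without epimerisation (the descriptor changes from S to R only because of priorities).

### Western bromobutenolide (C4–C7, C11–C13, C15)

Step 10
Reactants: 11 acrolein; 12 prop-1-yn-1-ylmagnesium bromide
Product: 13 rac-hex-1-en-4-yn-3-ol
Conditions: THF, −78 °C; aq. NH4Cl
Reagents that add atoms: none
Why: 1,2-Addition of an alkynyl Grignard reagent to the enal at low temperature; the carbinol is racemic and is resolved in step 12.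

Step 11
Reactants: 13 rac-hex-1-en-4-yn-3-ol
Product: 15 rac-(4Z)-5-iodohexa-1,4-dien-3-ol, via cyclic alkenylalanate 14 (not isolated)
Conditions: NaAlH2(OCH2CH2OCH3)2 (Red-Al), THF, 0 °C to rt; then I2, −78 °C
Reagents that add atoms: iodine, II
Why: Hydroxyl-directed trans-hydroalumination puts aluminium on the distal alkyne carbon and iodinolysis with retention gives the Z vinyl iodide (iodine cis to the carbinol carbon), which fixes the C4=C5 geometry of the target.

Step 12
Reactants: 15 rac-(4Z)-5-iodohexa-1,4-dien-3-ol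
Product: 16 (3S,4Z)-5-iodohexa-1,4-dien-3-ol
Conditions: Novozym 435 (immobilised Candida antarctica lipase B), vinyl acetate, MTBE, rt, to about 55 % conversion; chromatography
Reagents that add atoms: none
Why: Lipase kinetic resolution (Kazlauskas rule, vinyl as the medium group) acetylates the R enantiomer and leaves the S alcohol, the future C6 stereocentre, in high ee.

Step 13
Reactants: 16 (3S,4Z)-5-iodohexa-1,4-dien-3-ol; 17 2-(bromomethyl)acrylic acid
Product: 18 (3S,4Z)-5-iodohexa-1,4-dien-3-yl 2-(bromomethyl)acrylate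
Conditions: DCC, DMAP (5 mol %), CH2Cl2, 0 °C
Reagents that add atoms: none
Why: Steglich esterification forms the acyl–oxygen bond only, so the carbinol configuration is retained.

Step 14
Reactants: 18 (3S,4Z)-5-iodohexa-1,4-dien-3-yl 2-(bromomethyl)acrylate
Product: 19 (5S)-3-(bromomethyl)-5-[(Z)-2-iodoprop-1-en-1-yl]furan-2(5H)-one
Conditions: second-generation Grubbs catalyst (H2IMes)(PCy3)Cl2Ru=CHPh (5 mol %), CH2Cl2, 40 °C
Reagents that add atoms: none
Why: Ring-closing metathesis between the terminal vinyl group and the acrylate; the trisubstituted iodoalkene does not take part and the neutral conditions do not racemise the doubly allylic C6–H.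

### Side-chain acid

Step 15
Reactants: 20 tert-butyl acrylate; 21 acetaldehyde
Product: 22 rac-tert-butyl 3-hydroxy-2-methylidenebutanoate
Conditions: DABCO (cat.), neat, rt, several days
Reagents that add atoms: none
Why: Morita–Baylis–Hillman reaction; the stereocentre formed is removed in step 17.

Step 16
Reactants: 22 rac-tert-butyl 3-hydroxy-2-methylidenebutanoate
Product: 23 rac-tert-butyl 3-acetoxy-2-methylidenebutanoate
Conditions: Ac2O, pyridine, DMAP (cat.), CH2Cl2, 0 °C to rt
Reagents that add atoms: acetic anhydride, CC(=O)OC(C)=O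
Why: Routine acetylation of the secondary allylic alcohol.

Step 17
Reactants: 23 rac-tert-butyl 3-acetoxy-2-methylidenebutanoate
Product: 24 tert-butyl (2E)-2-(acetoxymethyl)but-2-enoate
Conditions: DABCO (20 mol %), THF, reflux
Reagents that add atoms: none
Why: Amine-catalysed 1,3-acetoxy transposition (SN2' then SN2') to the thermodynamically favoured primary allylic acetate, whose trisubstituted alkene is E (methyl trans to the ester).

Step 18
Reactants: 24 tert-butyl (2E)-2-(acetoxymethyl)but-2-enoate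
Product: 25 (2E)-2-(acetoxymethyl)but-2-enoic acid
Conditions: CF3CO2H, CH2Cl2, 0 °C to rt
Reagents that add atoms: none
Why: Acidolysis of the tert-butyl ester (loss of isobutene) leaves the acetate and the alkene geometry intact.

### Fragment union and endgame

Step 19
Reactants: 19 (5S)-3-(bromomethyl)-5-[(Z)-2-iodoprop-1-en-1-yl]furan-2(5H)-one; 10 (2R)-2-[(4-methoxybenzyl)oxy]-2-[(4R)-2,2,4-trimethyl-1,3-dioxolan-4-yl]acetaldehyde
Product: 27 seco-lactone alcohol (8α-OH; 6S,7R,8R,9S,10R), via allylzinc bromide 26 (not isolated)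
Conditions: Zn dust, THF/sat. aq. NH4Cl, rt
Reagents that add atoms: none
Why: Zinc Barbier carbonyl allylation (SE2') forms C7–C8 and the exo-methylene lactone; attack anti to the C6 alkenyl group sets C7 (trans-lactone), and a chair Zimmerman–Traxler transition state with the aldehyde residue equatorial, reinforced by chelation of the α-OPMB oxygen, should set C8 as the 8α (8R) alcohol, the epimer that step 28 inverts.

Step 20
Reactants: 27 seco-lactone alcohol (8α-OH)
Product: 28 8-O-TBS seco-lactone vinyl iodide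
Conditions: TBSOTf, 2,6-lutidine, CH2Cl2, −78 to 0 °C
Reagents that add atoms: tert-butyldimethylsilyl triflate, CC(C)(C)[Si](C)(C)OS(=O)(=O)C(F)(F)F
Why: Silylation of the hindered secondary alcohol with a non-nucleophilic base that leaves the Michael acceptor and acetonide alone; it stops C8–OH from forming a lactol with the later C1 aldehyde.

Step 21
Reactants: 28 8-O-TBS seco-lactone vinyl iodide; 29 trimethylsilylacetylene
Product: 30 8-O-TBS seco-lactone TMS-enyne
Conditions: Pd(PPh3)2Cl2 (5 mol %), CuI (10 mol %), Et3N, THF, rt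
Reagents that add atoms: none
Why: Sonogashira coupling of the vinyl iodide with retention of the Z geometry; the tertiary amine cannot add irreversibly to the α-methylene lactone, and C6 is no longer base-labile once the butenolide is saturated.

Step 22
Reactants: 30 8-O-TBS seco-lactone TMS-enyne
Product: 31 C1,C10-diol TMS-enyne
Conditions: AcOH/H2O/THF (4:1:1), 40 °C
Reagents that add atoms: none
Why: Mild acid hydrolysis of the terminal acetonide; the hindered secondary TBS ether, PMB ether, silylalkyne and lactone tolerate these conditions.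

Step 23
Reactants: 31 C1,C10-diol TMS-enyne
Product: 32 C1,C10-diol iodoalkyne
Conditions: N-iodosuccinimide, AgNO3 (10 mol %), acetone, rt, dark
Reagents that add atoms: N-iodosuccinimide, O=C1CCC(=O)N1I
Why: Silver-catalysed iododesilylation converts the alkynylsilane directly into the 1-iodoalkyne without touching the alkenes or alcohols.

Step 24
Reactants: 32 C1,C10-diol iodoalkyne
Product: 33 C10-hydroxy C1-aldehyde iodoalkyne
Conditions: SO3·pyridine, DMSO, iPr2NEt, CH2Cl2, 0 °C; used at once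
Reagents that add atoms: none
Why: Parikh–Doering oxidation takes the primary alcohol to the aldehyde without glycol cleavage; the tertiary C10–OH cannot be oxidised and the aldehyde has no α-hydrogen to epimerise.

Step 25
Reactants: 33 C10-hydroxy C1-aldehyde iodoalkyne
Product: 35 macrocyclic propargylic diol (C1 epimers), via alkynylchromium dichloride 34 (not isolated)
Conditions: CrCl2 (8 equiv), NiCl2 (2 mol %), degassed THF, rt, 2 mM, slow addition
Reagents that add atoms: none
Why: Intramolecular Nozaki–Hiyama–Kishi alkynylation: the iodoalkyne becomes an alkynylchromium species that adds only to the aldehyde, closing C1–C2 of the ten-membered ring at high dilution; the C1 configuration is irrelevant because it is oxidised next.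

Step 26
Reactants: 35 macrocyclic propargylic diol (C1 epimers)
Product: 37 8α-O-TBS 9-O-PMB furanone macrocycle, via hydroxy ynone 36 (not isolated)
Conditions: MnO2, CH2Cl2, rt; filter; then Ph3PAuNTf2 (5 mol %), CH2Cl2, rt
Reagents that add atoms: none
Why: MnO2 oxidises only the propargylic carbinol, and cationic univalent gold then activates the strained ynone for transannular 5-endo-dig attack of the C10 hydroxyl on C3, forming the bridged 3(2H)-furanone with C10 unchanged.

Step 27
Reactants: 37 8α-O-TBS 9-O-PMB furanone macrocycle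
Product: 38 8α-hydroxy 9-O-PMB furanone macrocycle
Conditions: HF·pyridine, pyridine/THF, 0 °C to rt
Reagents that add atoms: none
Why: Buffered, non-basic fluoride desilylation frees C8–OH without translactonisation or conjugate addition.

Step 28
Reactants: 38 8α-hydroxy 9-O-PMB furanone macrocycle; 25 (2E)-2-(acetoxymethyl)but-2-enoic acid
Product: 39 9-O-PMB ether of the target
Conditions: PPh3, DIAD (betaine pre-formed), toluene, 0 °C to rt
Reagents that add atoms: none
Why: Mitsunobu esterification: the 8α-hydroxyl is activated as an alkoxyphosphonium ion and displaced by the carboxylate in an SN2 step with inversion, giving the 8β (8S) ester; C9–O is masked so only C8 reacts.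

Step 29
Reactants: 39 9-O-PMB ether of the target
Product: 40 CNP0231561.3
Conditions: DDQ, CH2Cl2/pH 7 buffer, 0 °C
Reagents that add atoms: none
Why: Oxidative PMB cleavage under neutral conditions frees the C9 hydroxyl while the esters, the allylic acetate and both Michael acceptors stay intact.

## Compound list

1 | diethyl L-tartrate, diethyl (2R,3R)-2,3-dihydroxybutanedioate | CCOC(=O)[C@H](O)[C@@H](O)C(=O)OCC | starting material
2 | diethyl (4R,5R)-2-(4-methoxyphenyl)-1,3-dioxolane-4,5-dicarboxylate | CCOC(=O)[C@@H]1OC(c2ccc(OC)cc2)O[C@H]1C(=O)OCC | intermediate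
3 | [(4S,5S)-2-(4-methoxyphenyl)-1,3-dioxolane-4,5-diyl]dimethanol | OC[C@@H]1OC(c2ccc(OC)cc2)O[C@H]1CO | intermediate
4 | (4S,5S)-4,5-bis{[(tert-butyldimethylsilyl)oxy]methyl}-2-(4-methoxyphenyl)-1,3-dioxolane | CC(C)(C)[Si](C)(C)OC[C@@H]1OC(c2ccc(OC)cc2)O[C@H]1CO[Si](C)(C)C(C)(C)C | intermediate
5 | (2S,3S)-1,4-bis[(tert-butyldimethylsilyl)oxy]-3-[(4-methoxybenzyl)oxy]butan-2-ol | CC(C)(C)[Si](C)(C)OC[C@H](OCc1ccc(OC)cc1)[C@@H](O)CO[Si](C)(C)C(C)(C)C | intermediate
6 | (3S)-1,4-bis[(tert-butyldimethylsilyl)oxy]-3-[(4-methoxybenzyl)oxy]butan-2-one | CC(C)(C)[Si](C)(C)OC[C@H](OCc1ccc(OC)cc1)C(=O)CO[Si](C)(C)C(C)(C)C | intermediate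
7 | (2R,3S)-1,4-bis[(tert-butyldimethylsilyl)oxy]-3-[(4-methoxybenzyl)oxy]-2-methylbutan-2-ol | CC(C)(C)[Si](C)(C)OC[C@H](OCc1ccc(OC)cc1)[C@](C)(O)CO[Si](C)(C)C(C)(C)C | intermediate
8 | (2R,3S)-3-[(4-methoxybenzyl)oxy]-2-methylbutane-1,2,4-triol | OC[C@H](OCc1ccc(OC)cc1)[C@](C)(O)CO | intermediate
9 | (2S)-2-[(4-methoxybenzyl)oxy]-2-[(4R)-2,2,4-trimethyl-1,3-dioxolan-4-yl]ethan-1-ol | OC[C@H](OCc1ccc(OC)cc1)[C@@]1(C)COC(C)(C)O1 | intermediate
10 | (2R)-2-[(4-methoxybenzyl)oxy]-2-[(4R)-2,2,4-trimethyl-1,3-dioxolan-4-yl]acetaldehyde (C8 aldehyde, C9 OPMB, C10/C1 acetonide) | O=C[C@H](OCc1ccc(OC)cc1)[C@@]1(C)COC(C)(C)O1 | intermediate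
11 | acrolein | C=CC=O | starting material
12 | prop-1-yn-1-ylmagnesium bromide (THF solution) | CC#C[Mg]Br | starting material
13 | rac-hex-1-en-4-yn-3-ol | C=CC(O)C#CC | intermediate
14 | cyclic alkenylalanate from 13 (sodium 2,2-bis(2-methoxyethoxy)-3-methyl-5-vinyl-2,5-dihydro-1,2-oxaaluminol-2-uide) | [Na+].C=CC1C=C(C)[Al-](OCCOC)(OCCOC)O1 | intermediate (not isolated)
15 | rac-(4Z)-5-iodohexa-1,4-dien-3-ol | C=CC(O)/C=C(/C)I | intermediate
16 | (3S,4Z)-5-iodohexa-1,4-dien-3-ol | C=C[C@H](O)/C=C(/C)I | intermediate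
17 | 2-(bromomethyl)acrylic acid | C=C(CBr)C(=O)O | starting material
18 | (3S,4Z)-5-iodohexa-1,4-dien-3-yl 2-(bromomethyl)acrylate | C=C[C@H](OC(=O)C(=C)CBr)/C=C(/C)I | intermediate
19 | (5S)-3-(bromomethyl)-5-[(Z)-2-iodoprop-1-en-1-yl]furan-2(5H)-one | BrCC1=C[C@@H](/C=C(/C)I)OC1=O | intermediate
20 | tert-butyl acrylate | C=CC(=O)OC(C)(C)C | starting material
21 | acetaldehyde | CC=O | starting material
22 | rac-tert-butyl 3-hydroxy-2-methylidenebutanoate | CC(O)C(=C)C(=O)OC(C)(C)C | intermediate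
23 | rac-tert-butyl 3-acetoxy-2-methylidenebutanoate | CC(OC(C)=O)C(=C)C(=O)OC(C)(C)C | intermediate
24 | tert-butyl (2E)-2-(acetoxymethyl)but-2-enoate | C/C=C(/C(=O)OC(C)(C)C)COC(C)=O | intermediate
25 | (2E)-2-(acetoxymethyl)but-2-enoic acid | C/C=C(/C(=O)O)COC(C)=O | intermediate
26 | allylzinc bromide from 19, {[(5S)-5-[(Z)-2-iodoprop-1-en-1-yl]-2-oxo-2,5-dihydrofuran-3-yl]methyl}zinc bromide | Br[Zn]CC1=C[C@@H](/C=C(/C)I)OC1=O | intermediate (not isolated)
27 | (4R,5S)-4-{(1R,2S)-1-hydroxy-2-[(4-methoxybenzyl)oxy]-2-[(4R)-2,2,4-trimethyl-1,3-dioxolan-4-yl]ethyl}-5-[(Z)-2-iodoprop-1-en-1-yl]-3-methylideneoxolan-2-one (8α-OH; target numbering 6S,7R,8R,9S,10R) | C=C1C(=O)O[C@H](/C=C(/C)I)[C@H]1[C@@H](O)[C@H](OCc1ccc(OC)cc1)[C@@]1(C)COC(C)(C)O1 | intermediate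
28 | 8-O-TBS ether of 27 (6S,7S,8R,9S,10R) | C=C1C(=O)O[C@H](/C=C(/C)I)[C@H]1[C@@H](O[Si](C)(C)C(C)(C)C)[C@H](OCc1ccc(OC)cc1)[C@@]1(C)COC(C)(C)O1 | intermediate
29 | trimethylsilylacetylene | C#C[Si](C)(C)C | starting material
30 | as 28 but with a (Z)-2-methyl-4-(trimethylsilyl)but-1-en-3-yn-1-yl group on C6 (6R,7S,8R,9S,10R) | C=C1C(=O)O[C@H](/C=C(/C)C#C[Si](C)(C)C)[C@H]1[C@@H](O[Si](C)(C)C(C)(C)C)[C@H](OCc1ccc(OC)cc1)[C@@]1(C)COC(C)(C)O1 | intermediate
31 | diol from 30: C1 primary OH and C10 tertiary OH free, 8-OTBS, 9-OPMB, TMS-enyne (6R,7S,8R,9S,10R) | C=C1C(=O)O[C@H](/C=C(/C)C#C[Si](C)(C)C)[C@H]1[C@@H](O[Si](C)(C)C(C)(C)C)[C@H](OCc1ccc(OC)cc1)[C@](C)(O)CO | intermediate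
32 | as 31 but with a (Z)-4-iodo-2-methylbut-1-en-3-yn-1-yl group on C6 | C=C1C(=O)O[C@H](/C=C(/C)C#CI)[C@H]1[C@@H](O[Si](C)(C)C(C)(C)C)[C@H](OCc1ccc(OC)cc1)[C@](C)(O)CO | intermediate
33 | C1 aldehyde of 32 with free C10 tertiary OH (6R,7S,8R,9S,10S) | C=C1C(=O)O[C@H](/C=C(/C)C#CI)[C@H]1[C@@H](O[Si](C)(C)C(C)(C)C)[C@H](OCc1ccc(OC)cc1)[C@](C)(O)C=O | intermediate
34 | alkynylchromium dichloride from 33 (C–I replaced by C–CrCl2) | C=C1C(=O)O[C@H](/C=C(/C)C#C[Cr](Cl)Cl)[C@H]1[C@@H](O[Si](C)(C)C(C)(C)C)[C@H](OCc1ccc(OC)cc1)[C@](C)(O)C=O | intermediate (not isolated)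
35 | macrocyclic propargylic diol: ten-membered 4Z-en-2-yne carbocycle with trans-fused 6,12-α-methylene lactone, 1-OH (both epimers), 10-OH, 8α-OTBS, 9-OPMB (6R,7S,8R,9S,10R) | C=C1C(=O)O[C@@H]2/C=C(/C)C#CC(O)[C@@](C)(O)[C@@H](OCc3ccc(OC)cc3)[C@H](O[Si](C)(C)C(C)(C)C)[C@@H]12 | intermediate
36 | macrocyclic 10-hydroxy-2-yn-1-one from 35 (6R,7S,8R,9S,10S) | C=C1C(=O)O[C@@H]2/C=C(/C)C#CC(=O)[C@@](C)(O)[C@@H](OCc3ccc(OC)cc3)[C@H](O[Si](C)(C)C(C)(C)C)[C@@H]12 | intermediate (not isolated)
37 | furanoheliangolide core with 8α-OTBS and 9-OPMB (6R,7S,8R,9S,10S) | C=C1C(=O)O[C@@H]2/C=C(/C)C3=CC(=O)[C@@](C)(O3)[C@@H](OCc4ccc(OC)cc4)[C@H](O[Si](C)(C)C(C)(C)C)[C@@H]12 | intermediate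
38 | furanoheliangolide core with 8α-OH and 9-OPMB (6R,7R,8R,9S,10S) | C=C1C(=O)O[C@@H]2/C=C(/C)C3=CC(=O)[C@@](C)(O3)[C@@H](OCc4ccc(OC)cc4)[C@H](O)[C@@H]12 | intermediate
39 | 9-O-(4-methoxybenzyl) ether of the target, 8β ester (6R,7S,8S,9S,10S) | C=C1C(=O)O[C@@H]2/C=C(/C)C3=CC(=O)[C@@](C)(O3)[C@@H](OCc4ccc(OC)cc4)[C@@H](OC(=O)/C(=C/C)COC(C)=O)[C@@H]12 | intermediate
40 | CNP0231561.3 (6R,7S,8S,9S,10S) | C=C1C(=O)O[C@@H]2/C=C(/C)C3=CC(=O)[C@@](C)(O3)[C@@H](O)[C@@H](OC(=O)/C(=C/C)COC(C)=O)[C@@H]12 | target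

## Step count and risks

Total steps: 29. Longest linear sequence: 20 steps (steps 1–9, then 19–29, from diethyl L-tartrate).

**Step 25 (ten-membered ring closure).** The risks are ring strain, oligomerisation and the behaviour of the α-hydroxy aldehyde toward CrCl2. The fallback sets out from 28 and comes back at 35, closing the ring at C3–C4 instead of C1–C2. Acetonide hydrolysis of 28 (AcOH/H2O/THF) gives the vinyl-iodide diol F1. Parikh–Doering oxidation gives the vinyl-iodide hydroxy aldehyde F2. Aldehyde-selective addition of HC≡CMgBr (THF, −78 °C) gives the terminal-alkyne carbinol F3 (C1 epimers). An intramolecular Sonogashira coupling (Pd(PPh3)4, CuI, Et3N, THF, 1 mM) then delivers 35.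

**Step 28 (Mitsunobu inversion at the hindered C8).** The risks are elimination toward C7, no reaction, and phosphine addition to the Michael acceptors. The fallback sets out from 38 and comes back at 39, inverting by redox instead of SN2. Dess–Martin oxidation of 38 gives the macrocyclic 8-ketone F4. Chelation-controlled reduction with Zn(BH4)2 (Et2O, −30 °C; zinc bridges the C8 carbonyl and the C9 OPMB oxygen, hydride enters beside H-9, giving the 8,9-anti diol derivative) gives the 8β-alcohol F5. Yamaguchi esterification with 25 (2,4,6-Cl3C6H2COCl, Et3N, then DMAP, toluene), with retention, gives 39.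

**Step 19 (key coupling: C8 selectivity with a new α-alkoxy aldehyde).** The risk is a poor 8α:8β ratio if chelation by the PMB ether is weak in the aqueous medium. The fallback sets out from 27 obtained as a mixture and comes back at pure 27, setting C8 by ketone reduction instead of in the C–C bond-forming event. The mixture of 27 and its C8 epimer, the 8β-alcohol F6, is oxidised (Dess–Martin periodinane, NaHCO3) to the single seco-lactone 8-ketone F7. Reduction under non-chelating Felkin–Anh control (NaBH4, CeCl3·7H2O, MeOH, −78 °C; hydride anti to the C9–O bond, 8,9-syn) converges on 27.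

## Further compounds

F1 | step 25 | vinyl-iodide diol (28 without the acetonide: C1-OH and C10-OH free, 8-OTBS, 9-OPMB) | C=C1C(=O)O[C@H](/C=C(/C)I)[C@H]1[C@@H](O[Si](C)(C)C(C)(C)C)[C@H](OCc1ccc(OC)cc1)[C@](C)(O)CO
F2 | step 25 | vinyl-iodide hydroxy aldehyde (C1 aldehyde of F1) | C=C1C(=O)O[C@H](/C=C(/C)I)[C@H]1[C@@H](O[Si](C)(C)C(C)(C)C)[C@H](OCc1ccc(OC)cc1)[C@](C)(O)C=O
F3 | step 25 | terminal-alkyne carbinol (ethynyl adduct of F2, C1 epimers) | C=C1C(=O)O[C@H](/C=C(/C)I)[C@H]1[C@@H](O[Si](C)(C)C(C)(C)C)[C@H](OCc1ccc(OC)cc1)[C@](C)(O)C(O)C#C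
F4 | step 28 | macrocyclic 8-ketone (38 oxidised at C8) | C=C1C(=O)O[C@@H]2/C=C(/C)C3=CC(=O)[C@@](C)(O3)[C@@H](OCc4ccc(OC)cc4)C(=O)[C@@H]12
F5 | step 28 | 8β-alcohol (C8 epimer of 38) | C=C1C(=O)O[C@@H]2/C=C(/C)C3=CC(=O)[C@@](C)(O3)[C@@H](OCc4ccc(OC)cc4)[C@@H](O)[C@@H]12
F6 | step 19 | 8β-alcohol (C8 epimer of 27) | C=C1C(=O)O[C@H](/C=C(/C)I)[C@H]1[C@H](O)[C@H](OCc1ccc(OC)cc1)[C@@]1(C)COC(C)(C)O1
F7 | step 19 | seco-lactone 8-ketone (27 oxidised at C8) | C=C1C(=O)O[C@H](/C=C(/C)I)[C@H]1C(=O)[C@H](OCc1ccc(OC)cc1)[C@@]1(C)COC(C)(C)O1
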